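**Assumption:** elemane numbering is used in the text (ring C5–C10; C14 = CH2O carbon on C10; C11/C12/C13 = lactone α-carbon, carbonyl, methylene; C15 = CHO), and allyl 3-methylbut-2-enoate is made rather than bought.

## Retrosynthetic overview

1. Target 26 ⇐ 24 by allylic oxidation of the isopropenyl methyl; 24 ⇐ 23 by C14 acetylation.
2. Key disconnection, C6–C7: a 2-(methoxycarbonyl)allylindium, whose acrylate β-carbon C7 acts as a homoenolate donor, attacks the C6 aldehyde (lactol 21) intramolecularly. The cyclohexane closes first; the trans α-methylene lactone forms from the new C6 hydroxyl right after.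
3. 21 ⇐ lactone 14 (half-reduction/acetylation, glycol cleavage, Baylis–Hillman addition and SN2′ bromination); 14 ⇐ acid 12 by lactone reduction and translactonisation onto C6.
4. C5–C10 (quaternary C10 and C5 together): Ireland–Claisen rearrangement of senecioate 9 ⇐ cross-metathesis of α-methylene lactone 5 with 8.
5. 5 ⇐ (R)-glyceraldehyde acetonide + ethyl 2-(bromomethyl)acrylate (indium Barbier; sets C8, the only stereocentre taken from the chiral pool).

## Route

**Step 1**
Reactants: 1 diacetone-D-mannitol; 2 ethyl (bromomethyl)acrylate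
Product: 5 (5S)-5-[(4R)-2,2-dimethyl-1,3-dioxolan-4-yl]-3-methylideneoxolan-2-one, via (R)-glyceraldehyde acetonide 3 (not isolated), via anti hydroxy ester 4 (not isolated)
Conditions: NaIO4, NaHCO3, H2O/CH2Cl2, 0 °C to rt; CH2Cl2 phase added to the bromide, In powder, THF/H2O 1:1, rt; then PPTS (cat.), PhMe, 60 °C
Reagents that add atoms: none
Why: Glycol cleavage gives (R)-glyceraldehyde acetonide, and the indium-mediated Barbier 2-(ethoxycarbonyl)allylation (Dreiding–Schmidt lactone synthesis, the acrylate β-carbon reacting as a homoenolate donor) adds under Felkin–Anh, non-chelation control to give mainly the anti adduct, fixing C8 as S, before acid-catalysed lactonisation; the minor syn lactone is removed by chromatography.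

**Step 2**
Reactants: 6 allyl alcohol; 7 senecioyl chloride
Product: 8 prop-2-en-1-yl 3-methylbut-2-enoate
Conditions: pyridine, DMAP (cat.), CH2Cl2, 0 °C to rt
Reagents that add atoms: none
Why: Pyridine/DMAP-mediated acylation of the alcohol by the acid chloride (esterification); any deconjugation to the 3-enoate is harmless because both isomers give the same dienolate in step 4.

**Step 3**
Reactants: 5 α-methylene lactone; 8 allyl senecioate
Product: 9 2-[(3E,5S)-5-[(4R)-2,2-dimethyl-1,3-dioxolan-4-yl]-2-oxooxolan-3-ylidene]ethyl 3-methylbut-2-enoate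
Conditions: second-generation Hoveyda–Grubbs catalyst (H2IMes)Cl2Ru=CH(C6H4-2-OiPr) (5 mol %), excess allyl ester, CH2Cl2, 40 °C
Reagents that add atoms: none
Why: Olefin cross-metathesis between the 1,1-disubstituted α-methylene lactone and the excess terminal allyl ester gives the thermodynamic (E)-alkylidene lactone, the geometry needed for step 4; the conjugated trisubstituted senecioate alkene does not metathesise.

**Step 4**
Reactants: 9 alkylidene lactone senecioate
Product: 12 (2S)-2-[(3R,5S)-5-[(4R)-2,2-dimethyl-1,3-dioxolan-4-yl]-3-ethenyl-2-oxooxolan-3-yl]-3-methylbut-3-enoic acid, via silyl ketene acetal 10 (not isolated), via trimethylsilyl ester 11 (not isolated)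
Conditions: LiN(iPr)2, Me3SiCl (in situ quench), THF, −78 °C to rt; aq. citric acid work-up
Reagents that add atoms: none
Why: Ireland–Claisen rearrangement: kinetic γ-deprotonation of the s-cis senecioate and in situ silylation give the (1Z)-ketene acetal, whose chair [3,3] shift across the (E)-alkylidene lactone sets C5 relative to C10, and bond formation anti to the dioxolanyl group on the lactone (1,3-induction from C8) sets the absolute configuration of the new vinyl-bearing quaternary C10.

**Step 5**
Reactants: 12 Claisen acid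
Product: 14 (3S,4R)-4-[(2S)-2-[(4R)-2,2-dimethyl-1,3-dioxolan-4-yl]-2-hydroxyethyl]-4-ethenyl-3-(prop-1-en-2-yl)oxolan-2-one, via dihydroxy acid 13 (not isolated)
Conditions: LiBH4 (3 equiv), MeOH (1 equiv), THF, 0 to 40 °C; then 1 M HCl to pH 3, rt
Reagents that add atoms: none
Why: Chemoselective LiBH4 reduction of the lactone next to the inert lithium carboxylate, then acid-promoted γ-lactonisation of the C14 alcohol onto the C6 carboxyl (translactonisation), brings C14 to the alcohol level, frees the C8 hydroxyl and leaves every stereocentre untouched.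

**Step 6**
Reactants: 14 hydroxy lactone
Product: 16 (3S,4R)-4-[(2S)-2-acetoxy-2-[(4R)-2,2-dimethyl-1,3-dioxolan-4-yl]ethyl]-4-ethenyl-3-(prop-1-en-2-yl)oxolan-2-yl acetate, via lactol 15 (not isolated)
Conditions: iBu2AlH (2.2 equiv), CH2Cl2, −78 °C; then pyridine, DMAP, Ac2O, −78 to 0 °C
Reagents that add atoms: acetic anhydride, CC(=O)OC(C)=O
Why: Reductive acetylation: iBu2AlH half-reduces the lactone at −78 °C and the aluminium lactolate and the C8 alkoxide are acetylated in situ, so C6 is fixed at the aldehyde level as an anomeric acetate and the C8 acetate of the target is installed.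

**Step 7**
Reactants: 16 acetonide bis-acetate
Product: 17 (3S,4R)-4-[(2S)-2-acetoxy-3-oxopropyl]-4-ethenyl-3-(prop-1-en-2-yl)oxolan-2-yl acetate
Conditions: H5IO6 (1.5 equiv), EtOAc, rt
Reagents that add atoms: none
Why: Periodic acid hydrolyses the terminal acetonide and cleaves the resulting 1,2-diol in one operation (glycol cleavage), giving the C7 aldehyde without touching C8, the acetates or the alkenes.

**Step 8**
Reactants: 17 acetoxy aldehyde; 18 methyl acrylate
Product: 20 methyl (2Z,4S)-4-acetoxy-5-[(3R,4S)-5-acetoxy-3-ethenyl-4-(prop-1-en-2-yl)oxolan-3-yl]-2-(bromomethyl)pent-2-enoate, via Baylis–Hillman alcohol 19 (not isolated)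
Conditions: DABCO (50 mol %), excess methyl acrylate, dioxane, rt; aq. NH4Cl wash, concentrate; crude: NBS, Me2S, CH2Cl2, −20 to 0 °C
Reagents that add atoms: N-bromosuccinimide, O=C1CCC(=O)N1Br
Why: Morita–Baylis–Hillman reaction of the activated α-acetoxy aldehyde with methyl acrylate attaches C11, C12 and C13 (the configuration of the new C7 carbinol is irrelevant because C7 becomes sp2), and after the amine is washed out the bromodimethylsulfonium salt activates the crude alcohol so that SN2′ return of bromide (Corey–Kim-type allylic transposition) gives the conjugated (Z)-2-(bromomethyl)enoate without free bromine that could attack the other alkenes.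

**Step 9**
Reactants: 20 allylic bromide
Product: 23 (3aR,4S,6R,7S,7aR)-6-ethenyl-6-(hydroxymethyl)-3-methylidene-2-oxo-7-(prop-1-en-2-yl)octahydro-1-benzofuran-4-yl acetate, via lactol 21 (not isolated), via hydroxy ester 22 (not isolated)
Conditions: 0.1 M HCl, THF/H2O 3:1, rt; then In powder (3 equiv), 0.005 M, rt to 40 °C; crude: TsOH·H2O (cat.), CH2Cl2, rt
Reagents that add atoms: water, O
Why: Acid hydrolysis frees the lactol (masked C6 aldehyde), indium inserts into the allylic bromide, and the resulting 2-(methoxycarbonyl)allylindium, in which the acrylate β-carbon C7 is a homoenolate donor, adds to C6 in an intramolecular Barbier (Dreiding–Schmidt) allylation through the chair in which the C8 acetate, the C5 isopropenyl group and the forming C7–C11 and C6–O bonds are all equatorial, the axial C14 arm destabilising the alternative with an axial C6 oxygen that gives cis-fused lactones with unsubstituted tethers, so C6 (R) and C7 (R) are set trans and the γ-hydroxy ester closes to the lactone.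

**Step 10**
Reactants: 23 hydroxymethyl lactone
Product: 24 [(3aR,4S,6R,7S,7aR)-4-acetoxy-6-ethenyl-3-methylidene-2-oxo-7-(prop-1-en-2-yl)octahydro-1-benzofuran-6-yl]methyl acetate
Conditions: Ac2O, pyridine, DMAP (cat.), CH2Cl2, 0 °C to rt
Reagents that add atoms: acetic anhydride, CC(=O)OC(C)=O
Why: DMAP-catalysed acetylation of the neopentyl primary alcohol; no other hydroxyl is present.

**Step 11**
Reactants: 24 diacetate
Product: 26 [(3aR,4S,6R,7R,7aR)-4-acetoxy-6-ethenyl-3-methylidene-2-oxo-7-(3-oxoprop-1-en-2-yl)octahydro-1-benzofuran-6-yl]methyl acetate, via allylic alcohol 25 (not isolated)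
Conditions: SeO2 (0.5 equiv), tBuOOH (2 equiv), CH2Cl2, rt; then Dess–Martin periodinane, NaHCO3, rt
Reagents that add atoms: selenium dioxide, O=[Se]=O; tert-butyl hydroperoxide, CC(C)(C)OO
Why: Riley allylic oxidation (ene reaction then [2,3]-shift) attacks only the electron-rich isopropenyl group at its methyl (the vinyl group has no allylic hydrogen and the α-methylene lactone is electron-poor), and Dess–Martin oxidation of the alcohol formed alongside the aldehyde completes the enal; no stereocentre is affected.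

## Compound list

1 | 1,2:5,6-di-O-isopropylidene-D-mannitol (diacetone-D-mannitol) | CC1(C)OC[C@@H](O1)[C@@H](O)[C@H](O)[C@H]1COC(C)(C)O1 | starting material
2 | ethyl 2-(bromomethyl)prop-2-enoate (ethyl (bromomethyl)acrylate) | C=C(CBr)C(=O)OCC | starting material
3 | (4R)-2,2-dimethyl-1,3-dioxolane-4-carbaldehyde ((R)-glyceraldehyde acetonide) | CC1(C)OC[C@@H](O1)C=O | intermediate
4 | ethyl (4S)-4-[(4R)-2,2-dimethyl-1,3-dioxolan-4-yl]-4-hydroxy-2-methylidenebutanoate (anti adduct) | CCOC(=O)C(=C)C[C@H](O)[C@H]1COC(C)(C)O1 | intermediate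
5 | (5S)-5-[(4R)-2,2-dimethyl-1,3-dioxolan-4-yl]-3-methylideneoxolan-2-one (α-methylene lactone; lactone C5 = future C8) | C=C1C[C@H](OC1=O)[C@H]1COC(C)(C)O1 | intermediate
6 | prop-2-en-1-ol (allyl alcohol) | C=CCO | starting material
7 | 3-methylbut-2-enoyl chloride (senecioyl chloride) | CC(C)=CC(Cl)=O | starting material
8 | prop-2-en-1-yl 3-methylbut-2-enoate (allyl senecioate) | CC(C)=CC(=O)OCC=C | intermediate
9 | 2-[(3E,5S)-5-[(4R)-2,2-dimethyl-1,3-dioxolan-4-yl]-2-oxooxolan-3-ylidene]ethyl 3-methylbut-2-enoate | CC(C)=CC(=O)OC/C=C1\C[C@H](OC1=O)[C@H]1COC(C)(C)O1 | intermediate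
10 | (1Z)-O-trimethylsilyl ketene acetal of 9 (silyloxy cis to isopropenyl) | C=C(C)/C=C(\O[Si](C)(C)C)OC/C=C1\C[C@H](OC1=O)[C@H]1COC(C)(C)O1 | intermediate
11 | trimethylsilyl ester of 12 | C[Si](C)(C)OC(=O)[C@@H](C(C)=C)[C@]1(C=C)C[C@H](OC1=O)[C@H]1COC(C)(C)O1 | intermediate
12 | (2S)-2-[(3R,5S)-5-[(4R)-2,2-dimethyl-1,3-dioxolan-4-yl]-3-ethenyl-2-oxooxolan-3-yl]-3-methylbut-3-enoic acid | OC(=O)[C@@H](C(C)=C)[C@]1(C=C)C[C@H](OC1=O)[C@H]1COC(C)(C)O1 | intermediate
13 | (2S,3R,5S)-5-[(4R)-2,2-dimethyl-1,3-dioxolan-4-yl]-3-ethenyl-5-hydroxy-3-(hydroxymethyl)-2-(prop-1-en-2-yl)pentanoic acid | OC(=O)[C@@H](C(C)=C)[C@@](C=C)(CO)C[C@H](O)[C@H]1COC(C)(C)O1 | intermediate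
14 | (3S,4R)-4-[(2S)-2-[(4R)-2,2-dimethyl-1,3-dioxolan-4-yl]-2-hydroxyethyl]-4-ethenyl-3-(prop-1-en-2-yl)oxolan-2-one | CC(=C)[C@@H]1C(=O)OC[C@@]1(C=C)C[C@H](O)[C@H]1COC(C)(C)O1 | intermediate
15 | lactol of 14 (oxolan-2-ol, both anomers; aluminium alkoxide in the flask) | CC(=C)[C@@H]1C(O)OC[C@@]1(C=C)C[C@H](O)[C@H]1COC(C)(C)O1 | intermediate
16 | (3S,4R)-4-[(2S)-2-acetoxy-2-[(4R)-2,2-dimethyl-1,3-dioxolan-4-yl]ethyl]-4-ethenyl-3-(prop-1-en-2-yl)oxolan-2-yl acetate (both anomers) | CC(=C)[C@@H]1C(OC(C)=O)OC[C@@]1(C=C)C[C@H](OC(C)=O)[C@H]1COC(C)(C)O1 | intermediate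
17 | (3S,4R)-4-[(2S)-2-acetoxy-3-oxopropyl]-4-ethenyl-3-(prop-1-en-2-yl)oxolan-2-yl acetate (C7 aldehyde) | CC(=C)[C@@H]1C(OC(C)=O)OC[C@@]1(C=C)C[C@H](OC(C)=O)C=O | intermediate
18 | methyl prop-2-enoate (methyl acrylate) | C=CC(=O)OC | starting material
19 | methyl (4S)-4-acetoxy-5-[(3R,4S)-5-acetoxy-3-ethenyl-4-(prop-1-en-2-yl)oxolan-3-yl]-3-hydroxy-2-methylidenepentanoate (C7 epimers) | CC(=C)[C@@H]1C(OC(C)=O)OC[C@@]1(C=C)C[C@H](OC(C)=O)C(O)C(=C)C(=O)OC | intermediate
20 | methyl (2Z,4S)-4-acetoxy-5-[(3R,4S)-5-acetoxy-3-ethenyl-4-(prop-1-en-2-yl)oxolan-3-yl]-2-(bromomethyl)pent-2-enoate | CC(=C)[C@@H]1C(OC(C)=O)OC[C@@]1(C=C)C[C@H](OC(C)=O)/C=C(\CBr)C(=O)OC | intermediate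
21 | lactol of 20 (anomeric OH; in equilibrium with the open C6 aldehyde/C14 alcohol) | CC(=C)[C@@H]1C(O)OC[C@@]1(C=C)C[C@H](OC(C)=O)/C=C(\CBr)C(=O)OC | intermediate
22 | methyl 2-[6-acetoxy-4-ethenyl-2-hydroxy-4-(hydroxymethyl)-3-(prop-1-en-2-yl)cyclohexyl]prop-2-enoate, ring stereocentres as in 23 (C6–OH and C7 side chain trans-diequatorial) | C=C[C@]1(CO)C[C@H](OC(C)=O)[C@@H](C(=C)C(=O)OC)[C@H](O)[C@H]1C(C)=C | intermediate
23 | (3aR,4S,6R,7S,7aR)-6-ethenyl-6-(hydroxymethyl)-3-methylidene-2-oxo-7-(prop-1-en-2-yl)octahydro-1-benzofuran-4-yl acetate | C=C[C@]1(CO)C[C@H](OC(C)=O)[C@H]2C(=C)C(=O)O[C@@H]2[C@H]1C(C)=C | intermediate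
24 | [(3aR,4S,6R,7S,7aR)-4-acetoxy-6-ethenyl-3-methylidene-2-oxo-7-(prop-1-en-2-yl)octahydro-1-benzofuran-6-yl]methyl acetate | C=C[C@]1(COC(C)=O)C[C@H](OC(C)=O)[C@H]2C(=C)C(=O)O[C@@H]2[C@H]1C(C)=C | intermediate
25 | C15 allylic alcohol of 24 (7-(3-hydroxyprop-1-en-2-yl)) | C=C[C@]1(COC(C)=O)C[C@H](OC(C)=O)[C@H]2C(=C)C(=O)O[C@@H]2[C@H]1C(=C)CO | intermediate
26 | [(3aR,4S,6R,7R,7aR)-4-acetoxy-6-ethenyl-3-methylidene-2-oxo-7-(3-oxoprop-1-en-2-yl)octahydro-1-benzofuran-6-yl]methyl acetate (CNP0200597.1; elemane C5 R, C6 R, C7 R, C8 S, C10 R) | C=C[C@]1(COC(C)=O)C[C@H](OC(C)=O)[C@H]2C(=C)C(=O)O[C@@H]2[C@H]1C(=C)C=O | target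

## Step count

Total: 11 steps. Longest linear sequence: 10 steps (steps 1 and 3–11; step 2 is a one-step side branch).

## Three steps most likely to fail

**Step 9 (key cyclisation).** Three risks, in order:
- Unsubstituted tethers in this reaction type normally give cis-fused lactones. The trans outcome here rests on the axial C14 arm and on E/Z equilibration of the allylindium, which is a prediction.
- The allylindium carries a δ-acetoxy group (C8) and could undergo 1,4-elimination to a diene.
- The open aldehyde can epimerise at C5 or move the isopropenyl double bond into conjugation.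

Fallback, setting out from 20 and returning at 23: hydrolyse to lactol 21 as in step 9, then close the ring with an acyl-anion donor instead of the allylmetal. A thiazolium carbene (3-benzyl-5-(2-hydroxyethyl)-4-methylthiazolium chloride, Et3N, EtOH/THF, 60 °C) converts the C6 aldehyde into its Breslow intermediate, which attacks C7 in an intramolecular Stetter addition with loss of bromide. This gives the C6 ketone F1, in which C5 and C7 (both α to the ketone) settle equatorial. Reduction with Me4NBH(OAc)3 (MeCN/AcOH, −20 °C), delivered from the axial C14 hydroxyl, gives the equatorial C6 alcohol 22, and TsOH closes it to 23.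

**Step 4 (Ireland–Claisen).** Risks: competing deprotonation or amide addition at the alkylidene lactone, a slow [3,3] shift onto a fully substituted carbon, and only moderate facial control from the remote C8 substituent (roughly 5:1 expected, separable).

Fallback, setting out from 5 and returning at 12: cross-metathesis of 5 with (Z)-but-2-ene (same ruthenium catalyst) gives the ethylidene lactone F2. LiN(iPr)2 (THF, −78 °C) forms its dienolate, which adds through the α-carbon, anti to the dioxolanyl group, to (E)-3-methyl-1-nitrobuta-1,3-diene (from methacrolein and nitromethane) in a Michael reaction. This gives the nitro compound F3 with the vinyl-bearing quaternary C10 and C5 in place. NaNO2/AcOH/DMSO (35 °C) then converts CH2NO2 into CO2H, giving 12.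

**Step 8 (Baylis–Hillman addition and bromination on the α-acetoxy aldehyde).** Risks: epimerisation at C8 and acetyl migration from C8–O to the new C7–OH under prolonged amine catalysis, and residual amine quaternising the allylic bromide if the wash is incomplete.

Fallback, setting out from 17 and returning at 20: Horner–Wadsworth–Emmons olefination with methyl 3-[(tert-butyldimethylsilyl)oxy]-2-(dimethoxyphosphoryl)propanoate (LiCl, DBU, MeCN, 0 °C) gives the silyl ether enoate F4 (E/Z mixture; both isomers feed the same allylindium). Ph3PBr2 (CH2Cl2, 0 °C) converts the allylic silyl ether directly into bromide 20, skipping 19.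

## Further compounds

F1 | step 9 | methyl 2-[6-acetoxy-4-ethenyl-4-(hydroxymethyl)-2-oxo-3-(prop-1-en-2-yl)cyclohexyl]prop-2-enoate (C6 ketone; other centres as in 22) | C=C[C@]1(CO)C[C@H](OC(C)=O)[C@@H](C(=C)C(=O)OC)C(=O)[C@H]1C(C)=C
F2 | step 4 | (3E,5S)-5-[(4R)-2,2-dimethyl-1,3-dioxolan-4-yl]-3-ethylideneoxolan-2-one | C/C=C1\C[C@H](OC1=O)[C@H]1COC(C)(C)O1
F3 | step 4 | (3R,5S)-5-[(4R)-2,2-dimethyl-1,3-dioxolan-4-yl]-3-ethenyl-3-(3-methyl-1-nitrobut-3-en-2-yl)oxolan-2-one (side-chain centre as C5 of 12) | [O-][N+](=O)C[C@@H](C(C)=C)[C@]1(C=C)C[C@H](OC1=O)[C@H]1COC(C)(C)O1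
F4 | step 8 | methyl (4S)-4-acetoxy-5-[(3R,4S)-5-acetoxy-3-ethenyl-4-(prop-1-en-2-yl)oxolan-3-yl]-2-{[(tert-butyldimethylsilyl)oxy]methyl}pent-2-enoate (E/Z mixture) | CC(=C)[C@@H]1C(OC(C)=O)OC[C@@]1(C=C)C[C@H](OC(C)=O)C=C(CO[Si](C)(C)C(C)(C)C)C(=O)OC
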